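Ring C, the cyclohexane, is made by contracting a seven-membered ring. The bond between its two adjacent CH carbons shared with cyclooctene ring B (one bears the C=CH2 carbon, the other the methyl-substituted alkene carbon) is forged by a Favorskii rearrangement. The precursor is a 2-bromo-7-cyanocycloheptanone trans-fused to the ketal-protected ring D, reached from 2-methylcyclopentenone by asymmetric conjugate addition, Michael trapping and Dieckmann-type closure. In one operation the ketone carbon is extruded as an ester and, with the nitrile, supplies both ring-B branch carbons, equatorial by equilibration. The ester later becomes the methylene-bearing chain to ring A; McMurry coupling closes ring B.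

Key step: step 8

Remark: ring A = methylcyclopentane, ring B = cyclooctene, ring C = cyclohexane, ring D = hydroxycyclopentane; 2 and 15 (cis-jasmone) are taken as commercial.
Remark: from 13 on, the cyano-bearing carbon is drawn in its equatorial configuration; any epimer at this carbon should converge in step 17.

Step 1
Reactants: 1 2-methylcyclopent-2-en-1-one; 2 but-3-en-1-ylmagnesium bromide; 3 methyl acrylate
Product: 5 methyl 3-[(1R,5S)-5-(but-3-en-1-yl)-1-methyl-2-oxocyclopentyl]propanoate, via bromomagnesium enolate 4 (not isolated)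
Conditions: Cu(OTf)2 (5 mol %), chiral N-mesityl-N'-(1-hydroxy-4-methylpentan-2-yl)imidazolinium chloride (NHC precursor, 6 mol %, enantiomer chosen for the 5S product), 2 (1.3 equiv), Et2O, 0 °C; then 3 (2 equiv), −78 → −20 °C; aq. NH4Cl
Reagents that add atoms: none
Why: Copper-catalysed asymmetric conjugate addition of the Grignard reagent sets the β-stereocenter under ligand control, and the magnesium enolate then adds to methyl acrylate on the face opposite to the new butenyl group, which fixes the quaternary carbon trans to it (tandem conjugate addition–Michael reaction).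

Step 2
Reactants: 5 methyl 3-[(1R,5S)-5-(but-3-en-1-yl)-1-methyl-2-oxocyclopentyl]propanoate
Product: 6 methyl 3-[(1R,5S)-5-(but-3-en-1-yl)-1-methyl-2-oxocyclopent-3-en-1-yl]propanoate
Conditions: IBX (2 equiv), 4-methoxypyridine N-oxide (2 equiv), DMSO, 60 °C
Reagents that add atoms: none
Why: IBX dehydrogenation of the ketone can only proceed through the enol on the CH2 side, because the other α-carbon is quaternary, and should give the cyclopentenone without touching the terminal alkene or the ester.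

Step 3
Reactants: 6 methyl 3-[(1R,5S)-5-(but-3-en-1-yl)-1-methyl-2-oxocyclopent-3-en-1-yl]propanoate
Product: 7 methyl 3-[(1R,4S,5S)-5-(but-3-en-1-yl)-1-methyl-2-oxo-4-(propan-2-yl)cyclopentyl]propanoate
Conditions: iPrMgCl (1.5 equiv), CuBr·SMe2 (10 mol %), THF, −78 → −40 °C; aq. NH4Cl
Reagents that add atoms: isopropylmagnesium chloride CC(C)[Mg]Cl
Why: Copper-catalysed conjugate addition of the isopropyl Grignard reagent takes place anti to the substituent on the adjacent ring carbon, so the new isopropyl-bearing stereocenter is trans to the butenyl group (1,2-induction in a 4-substituted cyclopentenone).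

Step 4
Reactants: 7 methyl 3-[(1R,4S,5S)-5-(but-3-en-1-yl)-1-methyl-2-oxo-4-(propan-2-yl)cyclopentyl]propanoate
Product: 8 methyl 3-[(6R,7S,8S)-7-(but-3-en-1-yl)-6-methyl-8-(propan-2-yl)-1,4-dioxaspiro[4.4]nonan-6-yl]propanoate
Conditions: (Me3SiOCH2)2 (3 equiv), Me3SiOTf (5 mol %), CH2Cl2, −78 → −20 °C; pyridine quench
Reagents that add atoms: 1,2-bis(trimethylsilyloxy)ethane C[Si](C)(C)OCCO[Si](C)(C)C
Why: Silyl-triflate-catalysed ketalization with the bis-silyl ether of ethylene glycol protects the hindered ketone under aprotic conditions that leave the methyl ester and the alkene unchanged.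

Step 5
Reactants: 8 methyl 3-[(6R,7S,8S)-7-(but-3-en-1-yl)-6-methyl-8-(propan-2-yl)-1,4-dioxaspiro[4.4]nonan-6-yl]propanoate
Product: 10 methyl 3-[(6R,7S,8S)-7-(2-cyanoethyl)-6-methyl-8-(propan-2-yl)-1,4-dioxaspiro[4.4]nonan-6-yl]propanoate, via aldehyde 9 (not isolated)
Conditions: O3, CH2Cl2, −78 °C; PPh3, −78 → 23 °C; solvent exchange to THF; I2 (1.2 equiv), 28% aq. NH3, 23 °C
Reagents that add atoms: ammonia N
Why: Ozonolysis with reductive work-up cleaves the terminal alkene to the aldehyde, and iodine in aqueous ammonia converts this aldehyde through its aldimine into the nitrile (oxidative amination), so the side chain ends in a cyano group one carbon shorter.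

Step 6
Reactants: 10 methyl 3-[(6R,7S,8S)-7-(2-cyanoethyl)-6-methyl-8-(propan-2-yl)-1,4-dioxaspiro[4.4]nonan-6-yl]propanoate
Product: 11 (3'S,3a'S,8a'R)-8a'-methyl-6'-oxo-3'-(propan-2-yl)decahydrospiro[[1,3]dioxolane-2,1'-azulene]-5'-carbonitrile
Conditions: KOtBu (2.2 equiv), THF, 0 → 23 °C; aq. NH4Cl
Reagents that add atoms: none
Why: In this Dieckmann-type condensation the α-cyano carbanion attacks the ester carbonyl in a 7-exo-trig closure and loss of methoxide, driven by formation of the stabilized β-keto nitrile enolate, should give the cycloheptanone trans-fused to the cyclopentane because both arms sit trans on adjacent ring carbons.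

Step 7
Reactants: 11 (3'S,3a'S,8a'R)-8a'-methyl-6'-oxo-3'-(propan-2-yl)decahydrospiro[[1,3]dioxolane-2,1'-azulene]-5'-carbonitrile
Product: 12 (3'S,3a'S,8a'R)-7'-bromo-8a'-methyl-6'-oxo-3'-(propan-2-yl)decahydrospiro[[1,3]dioxolane-2,1'-azulene]-5'-carbonitrile
Conditions: LiN(iPr)2 (2.2 equiv), THF, −78 → −20 °C; N-bromosuccinimide (1.0 equiv), −78 °C; aq. NH4Cl
Reagents that add atoms: N-bromosuccinimide O=C1CCC(=O)N1Br
Why: The dianion of the β-keto nitrile reacts with the bromine donor at its more nucleophilic α'-carbon (dianion γ-functionalization), which places bromine on the CH2 flank of the ketone; the bromine-bearing center needs no control because it is destroyed in the next step.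

Step 8
Reactants: 12 (3'S,3a'S,8a'R)-7'-bromo-8a'-methyl-6'-oxo-3'-(propan-2-yl)decahydrospiro[[1,3]dioxolane-2,1'-azulene]-5'-carbonitrile
Product: 13 methyl (3'S,3a'S,5'S,6'S,7a'R)-5'-cyano-7a'-methyl-3'-(propan-2-yl)octahydrospiro[[1,3]dioxolane-2,1'-indene]-6'-carboxylate
Conditions: NaOMe (3 equiv), MeOH, 0 → 23 °C
Reagents that add atoms: sodium methoxide [Na+].[O-]C
Why: Methoxide converts 12 into its α-cyano enolate, whose carbon displaces the α'-bromide in a 3-exo-tet closure to a cyclopropanone in which the new σ-bond joins the two carbons that flanked the ketone. Methoxide then adds to the strained carbonyl and the three-membered ring opens toward the nitrile-stabilized carbanion, so the former ring carbonyl carbon is extruded as the methyl ester on the neighbouring carbon and the seven-membered ring has contracted to the cyclohexane ring C. The closest known reaction is the Favorskii rearrangement of 2-halocycloalkanones bearing an α'-ester group, which gives ring-contracted vicinal diesters. Ring C is thus closed by 3-exo-tet cyclization followed by fragmentation of the bicyclo[4.1.0]heptanone (net 1,2-shift of a ring carbon). Both new stereocenters are α to an ester or a nitrile and should be set by thermodynamic equilibration in NaOMe/MeOH to the equatorial positions of the rigid trans-fused chair, trans to each other. The step needs cyclopropanone formation to outrun retro-Claisen cleavage and needs regioselective opening; the first is secured by bromine on the CH2 flank, which keeps the β-keto nitrile as its unreactive enolate, the second by the nitrile.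

Step 9
Reactants: 13 methyl (3'S,3a'S,5'S,6'S,7a'R)-5'-cyano-7a'-methyl-3'-(propan-2-yl)octahydrospiro[[1,3]dioxolane-2,1'-indene]-6'-carboxylate
Product: 14 (3'S,3a'S,5'S,6'S,7a'R)-5'-cyano-N-methoxy-N,7a'-dimethyl-3'-(propan-2-yl)octahydrospiro[[1,3]dioxolane-2,1'-indene]-6'-carboxamide
Conditions: MeNH(OMe)·HCl (3 equiv), iPrMgCl (6 equiv), THF, −20 → 0 °C
Reagents that add atoms: N,O-dimethylhydroxylamine hydrochloride CNOC.Cl
Why: The chloromagnesium amide formed in the flask aminolyses the methyl ester to the Weinreb amide, while the hindered secondary nitrile and the ketal should be inert at this temperature.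

Step 10
Reactants: 15 3-methyl-2-[(2Z)-pent-2-en-1-yl]cyclopent-2-en-1-one (cis-jasmone)
Product: 17 2-(2-hydroxyethyl)-3-methylcyclopent-2-en-1-one, via keto aldehyde 16 (not isolated)
Conditions: O3, CH2Cl2/MeOH (4:1), −78 °C (Sudan red endpoint); then NaBH4 (1.0 equiv), −78 → −40 °C; aq. NH4Cl
Reagents that add atoms: ozone [O-][O+]=O
Why: Ozone attacks the electron-rich side-chain alkene much faster than the electron-poor tetrasubstituted enone alkene, and borohydride at low temperature reduces the resulting aldehyde in preference to the hindered conjugated ketone (ozonolysis with reductive work-up).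

Step 11
Reactants: 17 2-(2-hydroxyethyl)-3-methylcyclopent-2-en-1-one
Product: 18 2-(2-bromoethyl)-3-methylcyclopent-2-en-1-one
Conditions: CBr4, PPh3, CH2Cl2, 0 °C
Reagents that add atoms: tetrabromomethane BrC(Br)(Br)Br
Why: The Appel reaction converts the primary alcohol into the bromide under neutral conditions that leave the enone untouched.

Step 12
Reactants: 18 2-(2-bromoethyl)-3-methylcyclopent-2-en-1-one
Product: 19 (1S)-2-(2-bromoethyl)-3-methylcyclopent-2-en-1-ol
Conditions: (R)-2-methyl-CBS-oxazaborolidine (10 mol %), BH3·SMe2 (0.7 equiv), THF, −20 °C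
Reagents that add atoms: none
Why: In this CBS reduction the oxazaborolidine–borane complex distinguishes the substituted alkenyl flank of the ketone from the CH2 flank and delivers hydride to one face, which should set the (S)-carbinol center.

Step 13
Reactants: 19 (1S)-2-(2-bromoethyl)-3-methylcyclopent-2-en-1-ol
Product: 20 (1S,2S,3S)-2-(2-bromoethyl)-3-methylcyclopentan-1-ol
Conditions: H2 (50 bar), [Ir(cod)(PCy3)(py)]PF6 (5 mol %), CH2Cl2, 23 °C
Reagents that add atoms: none
Why: In this hydroxyl-directed hydrogenation the cationic iridium catalyst binds the allylic alcohol and adds both hydrogens to the tetrasubstituted alkene from the hydroxyl face, so the methyl and bromoethyl groups should end up cis to each other and trans to the hydroxyl group.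

Step 14
Reactants: 20 (1S,2S,3S)-2-(2-bromoethyl)-3-methylcyclopentan-1-ol
Product: 21 {[(1S,2S,3S)-2-(2-bromoethyl)-3-methylcyclopentyl]oxy}(tert-butyl)dimethylsilane
Conditions: tBuMe2SiOTf, 2,6-lutidine, CH2Cl2, 0 °C
Reagents that add atoms: tert-butyldimethylsilyl triflate CC(C)(C)[Si](C)(C)OS(=O)(=O)C(F)(F)F
Why: Silylation of the secondary alcohol with the silyl triflate and a hindered base protects it for the Grignard chemistry.

Step 15
Reactants: 14 (3'S,3a'S,5'S,6'S,7a'R)-5'-cyano-N-methoxy-N,7a'-dimethyl-3'-(propan-2-yl)octahydrospiro[[1,3]dioxolane-2,1'-indene]-6'-carboxamide; 21 {[(1S,2S,3S)-2-(2-bromoethyl)-3-methylcyclopentyl]oxy}(tert-butyl)dimethylsilane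
Product: 23 (3'S,3a'S,5'S,6'S,7a'R)-6'-{3-[(1S,2S,5S)-2-{[tert-butyl(dimethyl)silyl]oxy}-5-methylcyclopentyl]propanoyl}-7a'-methyl-3'-(propan-2-yl)octahydrospiro[[1,3]dioxolane-2,1'-indene]-5'-carbonitrile, via Grignard reagent 22 (not isolated)
Conditions: 21 (1.5 equiv), Mg turnings, THF, 40 °C; then 14, THF, 0 °C; aq. NH4Cl
Reagents that add atoms: none
Why: In this Weinreb ketone synthesis the primary alkylmagnesium bromide adds once to the N-methoxy-N-methylamide through a chelated tetrahedral intermediate that collapses to the ketone only on work-up, and the nitrile should not be attacked at 0 °C.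

Step 16
Reactants: 23 (3'S,3a'S,5'S,6'S,7a'R)-6'-{3-[(1S,2S,5S)-2-{[tert-butyl(dimethyl)silyl]oxy}-5-methylcyclopentyl]propanoyl}-7a'-methyl-3'-(propan-2-yl)octahydrospiro[[1,3]dioxolane-2,1'-indene]-5'-carbonitrile
Product: 24 (3'S,3a'S,5'S,6'S,7a'R)-6'-{4-[(1S,2S,5S)-2-{[tert-butyl(dimethyl)silyl]oxy}-5-methylcyclopentyl]but-1-en-2-yl}-7a'-methyl-3'-(propan-2-yl)octahydrospiro[[1,3]dioxolane-2,1'-indene]-5'-carbonitrile
Conditions: Ph3PCH3Br (3 equiv), KOtBu (3 equiv), THF, 0 → 40 °C
Reagents that add atoms: methyltriphenylphosphonium bromide C[P+](c1ccccc1)(c1ccccc1)c1ccccc1.[Br-]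
Why: Wittig methylenation turns the ketone into the 1,1-disubstituted alkene, and the adjacent ring carbon, epimerizable until this point, should stay in its more stable equatorial configuration.

Step 17
Reactants: 24 (3'S,3a'S,5'S,6'S,7a'R)-6'-{4-[(1S,2S,5S)-2-{[tert-butyl(dimethyl)silyl]oxy}-5-methylcyclopentyl]but-1-en-2-yl}-7a'-methyl-3'-(propan-2-yl)octahydrospiro[[1,3]dioxolane-2,1'-indene]-5'-carbonitrile
Product: 26 1-[(3'S,3a'S,5'S,6'S,7a'R)-6'-{4-[(1S,2S,5S)-2-{[tert-butyl(dimethyl)silyl]oxy}-5-methylcyclopentyl]but-1-en-2-yl}-7a'-methyl-3'-(propan-2-yl)octahydrospiro[[1,3]dioxolane-2,1'-indene]-5'-yl]ethan-1-one, via lithium ketiminate 25 (not isolated)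
Conditions: MeLi (3 equiv), Et2O, −20 → 0 °C; aq. NH4Cl, SiO2; then K2CO3, MeOH, 23 °C
Reagents that add atoms: methyllithium [Li]C; water O
Why: Methyllithium adds to the nitrile to give the N-lithio ketimine, which cannot react further and is hydrolysed to the methyl ketone, and carbonate then equilibrates the acetyl-bearing carbon to the equatorial position, trans to the neighbouring alkenyl branch.

Step 18
Reactants: 26 1-[(3'S,3a'S,5'S,6'S,7a'R)-6'-{4-[(1S,2S,5S)-2-{[tert-butyl(dimethyl)silyl]oxy}-5-methylcyclopentyl]but-1-en-2-yl}-7a'-methyl-3'-(propan-2-yl)octahydrospiro[[1,3]dioxolane-2,1'-indene]-5'-yl]ethan-1-one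
Product: 27 1-[(3'S,3a'S,5'S,6'S,7a'R)-6'-{4-[(1S,2S,5S)-2-hydroxy-5-methylcyclopentyl]but-1-en-2-yl}-7a'-methyl-3'-(propan-2-yl)octahydrospiro[[1,3]dioxolane-2,1'-indene]-5'-yl]ethan-1-one
Conditions: Bu4NF, THF, 23 °C
Reagents that add atoms: none
Why: Fluoride-mediated cleavage of the silyl ether frees the secondary alcohol.

Step 19
Reactants: 27 1-[(3'S,3a'S,5'S,6'S,7a'R)-6'-{4-[(1S,2S,5S)-2-hydroxy-5-methylcyclopentyl]but-1-en-2-yl}-7a'-methyl-3'-(propan-2-yl)octahydrospiro[[1,3]dioxolane-2,1'-indene]-5'-yl]ethan-1-one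
Product: 28 (2S,3S)-2-{3-[(3'S,3a'S,5'S,6'S,7a'R)-5'-acetyl-7a'-methyl-3'-(propan-2-yl)octahydrospiro[[1,3]dioxolane-2,1'-indene]-6'-yl]but-3-en-1-yl}-3-methylcyclopentan-1-one
Conditions: Dess–Martin periodinane, NaHCO3, CH2Cl2, 0 °C
Reagents that add atoms: none
Why: Dess–Martin oxidation under buffered, non-basic conditions should give the cyclopentanone without epimerizing its cis α-stereocenter.

Step 20
Reactants: 28 (2S,3S)-2-{3-[(3'S,3a'S,5'S,6'S,7a'R)-5'-acetyl-7a'-methyl-3'-(propan-2-yl)octahydrospiro[[1,3]dioxolane-2,1'-indene]-6'-yl]but-3-en-1-yl}-3-methylcyclopentan-1-one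
Product: 29 tetracyclic diene ketal (target skeleton with a 1,3-dioxolane in place of CHOH in ring D)
Conditions: TiCl3(DME)1.5 (8 equiv), Zn–Cu couple, DME, reflux; 28 added over 30 h by syringe pump
Reagents that add atoms: none
Why: In this McMurry coupling low-valent titanium joins the two ketones through a titanium pinacolate that is deoxygenated to the tetrasubstituted alkene, the closure of ring B being eight-membered with the ring-cis (Z) geometry enforced by the ring.

Step 21
Reactants: 29 tetracyclic diene ketal (target skeleton with a 1,3-dioxolane in place of CHOH in ring D)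
Product: 30 tetracyclic dienone (target skeleton with C=O in place of CHOH in ring D)
Conditions: pyridinium p-toluenesulfonate, acetone/H2O (10:1), 60 °C
Reagents that add atoms: water O
Why: Mild acid-catalysed hydrolysis removes the dioxolane and should not isomerize the exocyclic methylene or the tetrasubstituted alkene.

Step 22
Reactants: 30 tetracyclic dienone (target skeleton with C=O in place of CHOH in ring D)
Product: 31 target alcohol CNP0510481.1
Conditions: NaBH4, MeOH, 0 °C
Reagents that add atoms: none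
Why: Hydride should attack the cyclopentanone from the face opposite to the adjacent angular methyl group, which gives the alcohol cis to that methyl group as in the target (substrate-controlled reduction as for 17-keto steroids).

Compound list
1 | 2-methylcyclopent-2-en-1-one | CC1=CCCC1=O | starting material
2 | but-3-en-1-ylmagnesium bromide | C=CCC[Mg]Br | starting material
3 | methyl acrylate | C=CC(=O)OC | starting material
4 | bromomagnesium (3S)-3-(but-3-en-1-yl)-2-methylcyclopent-1-en-1-olate | C=CCC[C@H]1CCC(O[Mg]Br)=C1C | intermediate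
5 | methyl 3-[(1R,5S)-5-(but-3-en-1-yl)-1-methyl-2-oxocyclopentyl]propanoate | COC(=O)CC[C@@]1(C)C(=O)CC[C@@H]1CCC=C | intermediate
6 | methyl 3-[(1R,5S)-5-(but-3-en-1-yl)-1-methyl-2-oxocyclopent-3-en-1-yl]propanoate | COC(=O)CC[C@@]1(C)C(=O)C=C[C@@H]1CCC=C | intermediate
7 | methyl 3-[(1R,4S,5S)-5-(but-3-en-1-yl)-1-methyl-2-oxo-4-(propan-2-yl)cyclopentyl]propanoate | COC(=O)CC[C@@]1(C)C(=O)C[C@@H](C(C)C)[C@@H]1CCC=C | intermediate
8 | methyl 3-[(6R,7S,8S)-7-(but-3-en-1-yl)-6-methyl-8-(propan-2-yl)-1,4-dioxaspiro[4.4]nonan-6-yl]propanoate | COC(=O)CC[C@@]1(C)C2(OCCO2)C[C@@H](C(C)C)[C@@H]1CCC=C | intermediate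
9 | methyl 3-[(6R,7S,8S)-6-methyl-7-(3-oxopropyl)-8-(propan-2-yl)-1,4-dioxaspiro[4.4]nonan-6-yl]propanoate | COC(=O)CC[C@@]1(C)C2(OCCO2)C[C@@H](C(C)C)[C@@H]1CCC=O | intermediate
10 | methyl 3-[(6R,7S,8S)-7-(2-cyanoethyl)-6-methyl-8-(propan-2-yl)-1,4-dioxaspiro[4.4]nonan-6-yl]propanoate | COC(=O)CC[C@@]1(C)C2(OCCO2)C[C@@H](C(C)C)[C@@H]1CCC#N | intermediate
11 | (3'S,3a'S,8a'R)-8a'-methyl-6'-oxo-3'-(propan-2-yl)decahydrospiro[[1,3]dioxolane-2,1'-azulene]-5'-carbonitrile (cycloheptanone trans-fused to the ketal-protected cyclopentane) | N#CC1C(=O)CC[C@@]2(C)C3(OCCO3)C[C@@H](C(C)C)[C@@H]2C1 | intermediate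
12 | (3'S,3a'S,8a'R)-7'-bromo-8a'-methyl-6'-oxo-3'-(propan-2-yl)decahydrospiro[[1,3]dioxolane-2,1'-azulene]-5'-carbonitrile | N#CC1C(=O)C(Br)C[C@@]2(C)C3(OCCO3)C[C@@H](C(C)C)[C@@H]2C1 | intermediate
13 | methyl (3'S,3a'S,5'S,6'S,7a'R)-5'-cyano-7a'-methyl-3'-(propan-2-yl)octahydrospiro[[1,3]dioxolane-2,1'-indene]-6'-carboxylate | COC(=O)[C@H]1C[C@@]2(C)C3(OCCO3)C[C@@H](C(C)C)[C@@H]2C[C@@H]1C#N | intermediate
14 | (3'S,3a'S,5'S,6'S,7a'R)-5'-cyano-N-methoxy-N,7a'-dimethyl-3'-(propan-2-yl)octahydrospiro[[1,3]dioxolane-2,1'-indene]-6'-carboxamide | CON(C)C(=O)[C@H]1C[C@@]2(C)C3(OCCO3)C[C@@H](C(C)C)[C@@H]2C[C@@H]1C#N | intermediate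
15 | 3-methyl-2-[(2Z)-pent-2-en-1-yl]cyclopent-2-en-1-one (cis-jasmone) | CC/C=C\CC1=C(C)CCC1=O | starting material
16 | 2-(2-methyl-5-oxocyclopent-1-en-1-yl)acetaldehyde | O=CCC1=C(C)CCC1=O | intermediate
17 | 2-(2-hydroxyethyl)-3-methylcyclopent-2-en-1-one | OCCC1=C(C)CCC1=O | intermediate
18 | 2-(2-bromoethyl)-3-methylcyclopent-2-en-1-one | BrCCC1=C(C)CCC1=O | intermediate
19 | (1S)-2-(2-bromoethyl)-3-methylcyclopent-2-en-1-ol | BrCCC1=C(C)CC[C@@H]1O | intermediate
20 | (1S,2S,3S)-2-(2-bromoethyl)-3-methylcyclopentan-1-ol | BrCC[C@H]1[C@@H](C)CC[C@@H]1O | intermediate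
21 | {[(1S,2S,3S)-2-(2-bromoethyl)-3-methylcyclopentyl]oxy}(tert-butyl)dimethylsilane | BrCC[C@H]1[C@@H](C)CC[C@@H]1O[Si](C)(C)C(C)(C)C | intermediate
22 | bromo{2-[(1S,2S,5S)-2-{[tert-butyl(dimethyl)silyl]oxy}-5-methylcyclopentyl]ethyl}magnesium | Br[Mg]CC[C@H]1[C@@H](C)CC[C@@H]1O[Si](C)(C)C(C)(C)C | intermediate
23 | (3'S,3a'S,5'S,6'S,7a'R)-6'-{3-[(1S,2S,5S)-2-{[tert-butyl(dimethyl)silyl]oxy}-5-methylcyclopentyl]propanoyl}-7a'-methyl-3'-(propan-2-yl)octahydrospiro[[1,3]dioxolane-2,1'-indene]-5'-carbonitrile | CC(C)(C)[Si](C)(C)O[C@H]1CC[C@H](C)[C@@H]1CCC(=O)[C@H]1C[C@@]2(C)C3(OCCO3)C[C@@H](C(C)C)[C@@H]2C[C@@H]1C#N | intermediate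
24 | (3'S,3a'S,5'S,6'S,7a'R)-6'-{4-[(1S,2S,5S)-2-{[tert-butyl(dimethyl)silyl]oxy}-5-methylcyclopentyl]but-1-en-2-yl}-7a'-methyl-3'-(propan-2-yl)octahydrospiro[[1,3]dioxolane-2,1'-indene]-5'-carbonitrile | CC(C)(C)[Si](C)(C)O[C@H]1CC[C@H](C)[C@@H]1CCC(=C)[C@H]1C[C@@]2(C)C3(OCCO3)C[C@@H](C(C)C)[C@@H]2C[C@@H]1C#N | intermediate
25 | N-lithio ketimine of 26 (lithium ketiminate) | CC(C)(C)[Si](C)(C)O[C@H]1CC[C@H](C)[C@@H]1CCC(=C)[C@H]1C[C@@]2(C)C3(OCCO3)C[C@@H](C(C)C)[C@@H]2C[C@@H]1C(C)=N[Li] | intermediate
26 | 1-[(3'S,3a'S,5'S,6'S,7a'R)-6'-{4-[(1S,2S,5S)-2-{[tert-butyl(dimethyl)silyl]oxy}-5-methylcyclopentyl]but-1-en-2-yl}-7a'-methyl-3'-(propan-2-yl)octahydrospiro[[1,3]dioxolane-2,1'-indene]-5'-yl]ethan-1-one | CC(C)(C)[Si](C)(C)O[C@H]1CC[C@H](C)[C@@H]1CCC(=C)[C@H]1C[C@@]2(C)C3(OCCO3)C[C@@H](C(C)C)[C@@H]2C[C@@H]1C(C)=O | intermediate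
27 | 1-[(3'S,3a'S,5'S,6'S,7a'R)-6'-{4-[(1S,2S,5S)-2-hydroxy-5-methylcyclopentyl]but-1-en-2-yl}-7a'-methyl-3'-(propan-2-yl)octahydrospiro[[1,3]dioxolane-2,1'-indene]-5'-yl]ethan-1-one | O[C@H]1CC[C@H](C)[C@@H]1CCC(=C)[C@H]1C[C@@]2(C)C3(OCCO3)C[C@@H](C(C)C)[C@@H]2C[C@@H]1C(C)=O | intermediate
28 | (2S,3S)-2-{3-[(3'S,3a'S,5'S,6'S,7a'R)-5'-acetyl-7a'-methyl-3'-(propan-2-yl)octahydrospiro[[1,3]dioxolane-2,1'-indene]-6'-yl]but-3-en-1-yl}-3-methylcyclopentan-1-one | O=C1CC[C@H](C)[C@@H]1CCC(=C)[C@H]1C[C@@]2(C)C3(OCCO3)C[C@@H](C(C)C)[C@@H]2C[C@@H]1C(C)=O | intermediate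
29 | tetracyclic diene ketal (target skeleton with a 1,3-dioxolane in place of CHOH in ring D) | C=C1CC[C@@H]2/C(=C(/C)[C@H]3C[C@H]4[C@H](C(C)C)CC5(OCCO5)[C@]4(C)C[C@H]13)CC[C@@H]2C | intermediate
30 | tetracyclic dienone (target skeleton with C=O in place of CHOH in ring D) | C=C1CC[C@@H]2/C(=C(/C)[C@H]3C[C@H]4[C@H](C(C)C)CC(=O)[C@]4(C)C[C@H]13)CC[C@@H]2C | intermediate
31 | target alcohol CNP0510481.1 | C=C1CC[C@@H]2/C(=C(/C)[C@H]3C[C@H]4[C@H](C(C)C)C[C@@H](O)[C@]4(C)C[C@H]13)CC[C@@H]2C | target

Total step count: 22 (17 in the main line, 5 for the ring A fragment 21).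
Longest linear sequence: 17 steps (steps 1–9 and 15–22).

Steps most likely to fail

Step 8 (Favorskii ring contraction). Methoxide may add to the ketone and cleave the seven-membered ring by a retro-Claisen pathway, or displace bromide directly, before the cyclopropanone forms. The fallback is a Wolff ring contraction that sets out from 11 and comes back at 13. Formylation of the dianion of 11 with ethyl formate (LiN(iPr)2, THF, −78 → 0 °C) should give the α'-hydroxymethylene ketone F1. Deformylative diazo transfer (4-acetamidobenzenesulfonyl azide, Et3N, MeCN) should give the α'-diazo ketone F2. Irradiation at 300 nm in MeOH should then induce the Wolff rearrangement, in which the cyano-bearing ring carbon migrates to the carbene carbon and the ketene is trapped as the methyl ester; brief equilibration with NaOMe in MeOH should give 13.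

Step 20 (McMurry closure of ring B). Closure of the eight-membered ring may be slow enough for intermolecular coupling to compete, and the Lewis-acidic titanium chlorides at reflux may epimerize the cis α-stereocenter of the cyclopentanone. The fallback sets out from 28 and comes back at 29. Pinacol cyclization with SmI2 (THF, −78 → 0 °C) should give the cis-diol F3, thiocarbonyldiimidazole (toluene, 80 °C) the cyclic thionocarbonate F4, and Corey–Winter elimination with 1,3-dimethyl-2-phenyl-1,3,2-diazaphospholidine (40 °C) the alkene 29.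

Step 1 (tandem conjugate addition–Michael reaction). The ester enolate formed after the first Michael addition may oligomerize methyl acrylate, or the hindered magnesium enolate may be captured incompletely. The fallback sets out from 1 (with 2) and comes back at 5. The same copper-catalysed conjugate addition, quenched with Me3SiCl, should give the silyl enol ether F5. MeLi (THF, 0 °C) regenerates the lithium enolate, which should add at −78 °C to methyl 2-(trimethylsilyl)acrylate, whose silyl group stabilizes the adduct anion and stops oligomerization, to give the α-silyl ester F6. Protodesilylation with KF in MeOH should give 5.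

Further compounds
F1 | step 8 | (3'S,3a'S,8a'R)-7'-(hydroxymethylidene)-8a'-methyl-6'-oxo-3'-(propan-2-yl)decahydrospiro[[1,3]dioxolane-2,1'-azulene]-5'-carbonitrile | N#CC1C(=O)C(=CO)C[C@@]2(C)C3(OCCO3)C[C@@H](C(C)C)[C@@H]2C1
F2 | step 8 | (3'S,3a'S,8a'R)-7'-diazo-8a'-methyl-6'-oxo-3'-(propan-2-yl)decahydrospiro[[1,3]dioxolane-2,1'-azulene]-5'-carbonitrile | N#CC1C(=O)C(=[N+]=[N-])C[C@@]2(C)C3(OCCO3)C[C@@H](C(C)C)[C@@H]2C1
F3 | step 20 | tetracyclic cis-diol (29 with HO–C–C(CH3)–OH in place of the tetrasubstituted alkene) | C=C1CC[C@@H]2C(O)(C(C)(O)[C@H]3C[C@H]4[C@H](C(C)C)CC5(OCCO5)[C@]4(C)C[C@H]13)CC[C@@H]2C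
F4 | step 20 | cyclic thionocarbonate of the diol F3 | C=C1CC[C@@H]2C6(OC(=S)OC6(C)[C@H]3C[C@H]4[C@H](C(C)C)CC5(OCCO5)[C@]4(C)C[C@H]13)CC[C@@H]2C
F5 | step 1 | {[(3S)-3-(but-3-en-1-yl)-2-methylcyclopent-1-en-1-yl]oxy}trimethylsilane | C=CCC[C@H]1CCC(O[Si](C)(C)C)=C1C
F6 | step 1 | methyl 3-[(1R,5S)-5-(but-3-en-1-yl)-1-methyl-2-oxocyclopentyl]-2-(trimethylsilyl)propanoate | COC(=O)C(C[C@@]1(C)C(=O)CC[C@@H]1CCC=C)[Si](C)(C)C
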